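## Retrosynthetic overview

1. Target 21 ← double O-debenzylation of bis-benzyl ether 20 (both outer phenols carried as benzyl ethers).
2. Central resorcinol monomethyl ether ring of 20 ← aromatisation (α'-selenenylation, selenoxide elimination) of methyl enol ether 15, so mono-O-methylation is fixed before the ring is aromatic.
3. 15 ← 2-benzylated dione 14 ← reductive Knoevenagel coupling of dione 11 with 4-(benzyloxy)benzaldehyde 12.
4. 11 ← Michael addition of dimethyl malonate 7 to enone 6, Claisen (Dieckmann) closure, decarboxylation; this builds the only ring made in the route (both outer rings are bought).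
5. 6 ← Wittig olefination of aldehyde 4 ← dihydrocoumarin 1 (reduction, phenol benzylation, oxidation).

Assumption: the target has no stereocentre and no stereogenic double bond, so it is achiral and no enantiocontrol is needed; chiral intermediates are used as racemates.

## Route

Step 1
Reactants: 1 dihydrocoumarin (3,4-dihydro-2H-chromen-2-one)
Product: 2 2-(3-hydroxypropyl)phenol
Conditions: LiAlH4 (1.2 equiv), THF, 0 °C to rt; Fieser work-up
Reagents that add atoms: none
Why: Hydride reduction of the aryl lactone opens it cleanly to the phenol–primary alcohol pair.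

Step 2
Reactants: 2 2-(3-hydroxypropyl)phenol
Product: 3 3-[2-(benzyloxy)phenyl]propan-1-ol
Conditions: BnBr (1.05 equiv), K2CO3 (1.5 equiv), acetone, reflux
Reagents that add atoms: benzyl bromide, BrCc1ccccc1
Why: Williamson etherification; K2CO3 deprotonates only the phenol, so the aliphatic alcohol is untouched.

Step 3
Reactants: 3 3-[2-(benzyloxy)phenyl]propan-1-ol
Product: 4 3-[2-(benzyloxy)phenyl]propanal
Conditions: TEMPO (10 mol %), PhI(OAc)2 (1.1 equiv), CH2Cl2, rt
Reagents that add atoms: none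
Why: TEMPO/oxoammonium oxidation stops at the aldehyde and does not touch the aryl benzyl ether.

Step 4
Reactants: 4 3-[2-(benzyloxy)phenyl]propanal; 5 1-(triphenyl-λ5-phosphanylidene)propan-2-one
Product: 6 (E)-6-[2-(benzyloxy)phenyl]hex-3-en-2-one
Conditions: toluene, 80 °C
Reagents that add atoms: none
Why: Wittig olefination with a stabilised ylide gives the (E)-enone without self-aldol of the aldehyde; the alkene geometry is lost later anyway.

Step 5
Reactants: 6 (E)-6-[2-(benzyloxy)phenyl]hex-3-en-2-one; 7 dimethyl malonate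
Product: 9 methyl 6-{2-[2-(benzyloxy)phenyl]ethyl}-2,4-dioxocyclohexane-1-carboxylate (racemic), via Michael adduct 8 (not isolated)
Conditions: NaOMe (1.1 equiv), MeOH, reflux; then cold 1 M HCl
Reagents that add atoms: none
Why: Intermolecular Michael addition of the malonate anion to the enone, then intramolecular Claisen (Dieckmann) attack of the methyl-ketone enolate on an ester, driven by the stable β-diketone enolate.

Step 6
Reactants: 9 methyl 6-{2-[2-(benzyloxy)phenyl]ethyl}-2,4-dioxocyclohexane-1-carboxylate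
Product: 11 5-{2-[2-(benzyloxy)phenyl]ethyl}cyclohexane-1,3-dione, via keto acid 10 (not isolated)
Conditions: 2 M NaOH aq, reflux; then HCl to pH 2, 80 °C until CO2 evolution stops
Reagents that add atoms: none
Why: Saponification then decarboxylation of the β-keto acid; the aryl benzyl ether is stable to aqueous base and dilute acid.

Step 7
Reactants: 11 5-{2-[2-(benzyloxy)phenyl]ethyl}cyclohexane-1,3-dione; 12 4-(benzyloxy)benzaldehyde
Product: 14 2-{[4-(benzyloxy)phenyl]methyl}-5-{2-[2-(benzyloxy)phenyl]ethyl}cyclohexane-1,3-dione, via Knoevenagel enedione 13 (not isolated)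
Conditions: Hantzsch ester (1.05 equiv), L-proline (20 mol %), CH2Cl2, rt
Reagents that add atoms: none
Why: Organocatalytic Knoevenagel (aldol-type) condensation with in-situ conjugate transfer hydrogenation; the arylidene dione is reduced before a second dione can add, so only C-monobenzylation occurs.

Step 8
Reactants: 14 2-{[4-(benzyloxy)phenyl]methyl}-5-{2-[2-(benzyloxy)phenyl]ethyl}cyclohexane-1,3-dione
Product: 15 2-{[4-(benzyloxy)phenyl]methyl}-5-{2-[2-(benzyloxy)phenyl]ethyl}-3-methoxycyclohex-2-en-1-one (racemic)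
Conditions: MeOH, HC(OMe)3 (3 equiv), p-TsOH·H2O (5 mol %), 60 °C
Reagents that add atoms: methanol, CO (the OCH3 group; trimethyl orthoformate, COC(OC)OC, scavenges the water and is an equivalent OCH3 source)
Why: Acid-catalysed vinylogous esterification stops at the mono enol ether, and the two carbonyls of 14 are equivalent, so one product forms.

Step 9
Reactants: 15 2-{[4-(benzyloxy)phenyl]methyl}-5-{2-[2-(benzyloxy)phenyl]ethyl}-3-methoxycyclohex-2-en-1-one
Product: 17 trans-2-{[4-(benzyloxy)phenyl]methyl}-5-{2-[2-(benzyloxy)phenyl]ethyl}-3-methoxy-6-(phenylselanyl)cyclohex-2-en-1-one (racemic), via lithium dienolate 16 (not isolated)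
Conditions: LDA (1.1 equiv, commercial solution), THF, −78 °C; PhSeCl (1.15 equiv), −78 °C; NH4Cl aq
Reagents that add atoms: benzeneselenenyl chloride, Cl[Se]c1ccccc1
Why: Kinetic α'-deprotonation of the vinylogous ester (Stork–Danheiser-type enolate) and α-selenenylation anti to the C5 side chain; the two stereocentres are transient and vanish on aromatisation.

Step 10
Reactants: 17 trans-2-{[4-(benzyloxy)phenyl]methyl}-5-{2-[2-(benzyloxy)phenyl]ethyl}-3-methoxy-6-(phenylselanyl)cyclohex-2-en-1-one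
Product: 20 2-{[4-(benzyloxy)phenyl]methyl}-5-{2-[2-(benzyloxy)phenyl]ethyl}-3-methoxyphenol, via selenoxide 18 (not isolated), via cyclohexadienone 19 (not isolated)
Conditions: 30 % H2O2 (2.5 equiv), pyridine (2 equiv), CH2Cl2, 0 °C to rt; Na2S2O3/NaHCO3 wash
Reagents that add atoms: none
Why: Selenoxide syn-elimination (the C5–H is cis to selenium in the trans isomer) gives the 2,5-cyclohexadienone, which tautomerises irreversibly to the phenol.

Step 11
Reactants: 20 2-{[4-(benzyloxy)phenyl]methyl}-5-{2-[2-(benzyloxy)phenyl]ethyl}-3-methoxyphenol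
Product: 21 2-[(4-hydroxyphenyl)methyl]-5-[2-(2-hydroxyphenyl)ethyl]-3-methoxyphenol (target)
Conditions: H2 (1 atm), 10 % Pd/C, EtOAc–MeOH 1:1, rt
Reagents that add atoms: none
Why: Catalytic hydrogenolysis removes both aryl benzyl ethers; the methyl ether, the diarylmethane CH2 and the bibenzyl bridge are inert under these conditions.

## Compound list

1 | dihydrocoumarin (3,4-dihydro-2H-chromen-2-one) | O=C1CCc2ccccc2O1 | starting material
2 | 2-(3-hydroxypropyl)phenol | OCCCc1ccccc1O | intermediate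
3 | 3-[2-(benzyloxy)phenyl]propan-1-ol | OCCCc1ccccc1OCc1ccccc1 | intermediate
4 | 3-[2-(benzyloxy)phenyl]propanal | O=CCCc1ccccc1OCc1ccccc1 | intermediate
5 | 1-(triphenyl-λ5-phosphanylidene)propan-2-one | CC(=O)C=P(c1ccccc1)(c1ccccc1)c1ccccc1 | starting material
6 | (E)-6-[2-(benzyloxy)phenyl]hex-3-en-2-one | CC(=O)/C=C/CCc1ccccc1OCc1ccccc1 | intermediate
7 | dimethyl malonate | COC(=O)CC(=O)OC | starting material
8 | dimethyl 2-{1-[2-(benzyloxy)phenyl]-5-oxohexan-3-yl}propanedioate (racemic) | COC(=O)C(C(=O)OC)C(CCc1ccccc1OCc1ccccc1)CC(C)=O | intermediate (not isolated)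
9 | methyl 6-{2-[2-(benzyloxy)phenyl]ethyl}-2,4-dioxocyclohexane-1-carboxylate (racemic, drawn as keto form) | COC(=O)C1C(=O)CC(=O)CC1CCc1ccccc1OCc1ccccc1 | intermediate
10 | 6-{2-[2-(benzyloxy)phenyl]ethyl}-2,4-dioxocyclohexane-1-carboxylic acid (racemic) | OC(=O)C1C(=O)CC(=O)CC1CCc1ccccc1OCc1ccccc1 | intermediate (not isolated)
11 | 5-{2-[2-(benzyloxy)phenyl]ethyl}cyclohexane-1,3-dione (achiral) | O=C1CC(=O)CC(CCc2ccccc2OCc2ccccc2)C1 | intermediate
12 | 4-(benzyloxy)benzaldehyde | O=Cc1ccc(OCc2ccccc2)cc1 | starting material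
13 | 2-{[4-(benzyloxy)phenyl]methylidene}-5-{2-[2-(benzyloxy)phenyl]ethyl}cyclohexane-1,3-dione | O=C1CC(CCc2ccccc2OCc2ccccc2)CC(=O)C1=Cc1ccc(OCc2ccccc2)cc1 | intermediate (not isolated)
14 | 2-{[4-(benzyloxy)phenyl]methyl}-5-{2-[2-(benzyloxy)phenyl]ethyl}cyclohexane-1,3-dione (drawn as keto form) | O=C1CC(CCc2ccccc2OCc2ccccc2)CC(=O)C1Cc1ccc(OCc2ccccc2)cc1 | intermediate
15 | 2-{[4-(benzyloxy)phenyl]methyl}-5-{2-[2-(benzyloxy)phenyl]ethyl}-3-methoxycyclohex-2-en-1-one (racemic) | COC1=C(Cc2ccc(OCc3ccccc3)cc2)C(=O)CC(CCc2ccccc2OCc2ccccc2)C1 | intermediate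
16 | lithium 6-{[4-(benzyloxy)phenyl]methyl}-3-{2-[2-(benzyloxy)phenyl]ethyl}-5-methoxycyclohexa-1,5-dien-1-olate (racemic) | [Li+].COC1=C(Cc2ccc(OCc3ccccc3)cc2)C([O-])=CC(CCc2ccccc2OCc2ccccc2)C1 | intermediate (not isolated)
17 | trans-2-{[4-(benzyloxy)phenyl]methyl}-5-{2-[2-(benzyloxy)phenyl]ethyl}-3-methoxy-6-(phenylselanyl)cyclohex-2-en-1-one (racemic; one enantiomer drawn to show the 5,6-trans relation) | COC1=C(Cc2ccc(OCc3ccccc3)cc2)C(=O)[C@@H]([Se]c2ccccc2)[C@H](CCc2ccccc2OCc2ccccc2)C1 | intermediate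
18 | trans-6-(benzeneseleninyl)-2-{[4-(benzyloxy)phenyl]methyl}-5-{2-[2-(benzyloxy)phenyl]ethyl}-3-methoxycyclohex-2-en-1-one (racemic, mixture at Se) | COC1=C(Cc2ccc(OCc3ccccc3)cc2)C(=O)[C@@H]([Se](=O)c2ccccc2)[C@H](CCc2ccccc2OCc2ccccc2)C1 | intermediate (not isolated)
19 | 2-{[4-(benzyloxy)phenyl]methyl}-5-{2-[2-(benzyloxy)phenyl]ethyl}-3-methoxycyclohexa-2,5-dien-1-one | COC1=C(Cc2ccc(OCc3ccccc3)cc2)C(=O)C=C(CCc2ccccc2OCc2ccccc2)C1 | intermediate (not isolated)
20 | 2-{[4-(benzyloxy)phenyl]methyl}-5-{2-[2-(benzyloxy)phenyl]ethyl}-3-methoxyphenol | COc1cc(CCc2ccccc2OCc2ccccc2)cc(O)c1Cc1ccc(OCc2ccccc2)cc1 | intermediate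
21 | 2-[(4-hydroxyphenyl)methyl]-5-[2-(2-hydroxyphenyl)ethyl]-3-methoxyphenol (CNP0353999.0, achiral) | COc1cc(CCc2ccccc2O)cc(O)c1Cc1ccc(O)cc1 | target

## Summary

Total step count: 11. Longest linear sequence: 11 steps (1 → 21); compounds 5, 7 and 12 are bought and used directly.

Steps most likely to fail:

Step 5 (Michael–Claisen annulation; the enone may isomerise or oligomerise under methoxide before malonate adds). The fallback sets out from aldehyde 4 and swaps the donor and acceptor roles. Horner–Wadsworth–Emmons reaction of 4 with triethyl phosphonoacetate/NaH in THF gives ethyl (E)-5-[2-(benzyloxy)phenyl]pent-2-enoate F1. Ethyl acetoacetate/NaOEt in refluxing EtOH adds to F1 to give diethyl 2-acetyl-3-{2-[2-(benzyloxy)phenyl]ethyl}pentanedioate F2, which closes in the same pot to ethyl 6-{2-[2-(benzyloxy)phenyl]ethyl}-2,4-dioxocyclohexane-1-carboxylate F3. Saponification of F3 with aqueous NaOH comes back to the route at keto acid 10, which gives 11 on the acidification of step 6.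

Step 9 (α'-selenenylation; proton exchange between enolate 16 and the more acidic product 17 can give bis-selenide and returned 15). The fallback sets out from 15 and replaces the selenium chemistry by a Saegusa–Ito dehydrogenation. LDA then TMSCl in THF at −78 °C traps the enolate as ({6-{[4-(benzyloxy)phenyl]methyl}-3-{2-[2-(benzyloxy)phenyl]ethyl}-5-methoxycyclohexa-1,5-dien-1-yl}oxy)trimethylsilane F4. Pd(OAc)2 (1.05 equiv) in MeCN at rt converts F4 into dienone 19, where it comes back to the route; 19 tautomerises to 20.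

Step 10 (selenoxide elimination; the electron-rich phenol 20 is born in the presence of H2O2 and electrophilic Se(IV) and may be over-oxidised or selenenylated). The fallback sets out from 15 and uses a sulfoxide that eliminates thermally with no oxidant present. LDA (2.2 equiv) then methyl benzenesulfinate in THF, −78 to 0 °C, gives 6-(benzenesulfinyl)-2-{[4-(benzyloxy)phenyl]methyl}-5-{2-[2-(benzyloxy)phenyl]ethyl}-3-methoxycyclohex-2-en-1-one F5. Heating F5 in toluene at 110 °C over CaCO3 effects syn-elimination to dienone 19, where it comes back to the route; 19 tautomerises to 20.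

## Further compounds

F1 | step 5 | ethyl (E)-5-[2-(benzyloxy)phenyl]pent-2-enoate | CCOC(=O)/C=C/CCc1ccccc1OCc1ccccc1
F2 | step 5 | diethyl 2-acetyl-3-{2-[2-(benzyloxy)phenyl]ethyl}pentanedioate | CCOC(=O)CC(CCc1ccccc1OCc1ccccc1)C(C(C)=O)C(=O)OCC
F3 | step 5 | ethyl 6-{2-[2-(benzyloxy)phenyl]ethyl}-2,4-dioxocyclohexane-1-carboxylate | CCOC(=O)C1C(=O)CC(=O)CC1CCc1ccccc1OCc1ccccc1
F4 | step 9 | ({6-{[4-(benzyloxy)phenyl]methyl}-3-{2-[2-(benzyloxy)phenyl]ethyl}-5-methoxycyclohexa-1,5-dien-1-yl}oxy)trimethylsilane | COC1=C(Cc2ccc(OCc3ccccc3)cc2)C(O[Si](C)(C)C)=CC(CCc2ccccc2OCc2ccccc2)C1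
F5 | step 10 | 6-(benzenesulfinyl)-2-{[4-(benzyloxy)phenyl]methyl}-5-{2-[2-(benzyloxy)phenyl]ethyl}-3-methoxycyclohex-2-en-1-one | COC1=C(Cc2ccc(OCc3ccccc3)cc2)C(=O)C(S(=O)c2ccccc2)C(CCc2ccccc2OCc2ccccc2)C1
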